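The constant I wanted was the one that turns [Z][Q] into E, so I opened a ledger for Q, the limiting reagent at 0.950 equiv to Z in both flasks.

| flask | Z | Q | remark | time |
|---|---|---|---|---|
| epsilon | 0.015 M | 0.95 equiv (fed, over 80 min) | run made earlier |  |
| alpha | 0.035 M | 0.95 equiv (fed, over 80 min) | run made earlier |  |
| theta | 0.023 M | 0.47 equiv (fed, over 80 min) | run made earlier |  |
| oak | 0.023 M | 0.950 equiv | everything together at the start | 1.5 h |
| cedar | 0.023 M | 0.950 equiv (fed, over 80 min) |  | 1.5 h |

| run | time / min | E / % | Z / % |
|---|---|---|---|
| epsilon | 8.00 | 0 | 91.7 |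
| epsilon | 25.0 | 3.0 | 76.3 |
| epsilon | 40.0 | 7.4 | 63.5 |
| epsilon | 60.0 | 12.7 | 52.7 |
| epsilon | 90.0 | 20.2 | 35.6 |
| alpha | 8.00 | 0 | 85.5 |
| alpha | 25.0 | 5.1 | 62.0 |
| alpha | 40.0 | 10.5 | 45.7 |
| alpha | 60.0 | 18.3 | 31.2 |
| alpha | 90.0 | 26.8 | 19.2 |
| theta | 8.00 | 0 | 88.4 |
| theta | 15.0 | 0.6 | 81.2 |
| theta | 25.0 | 0.2 | 71.5 |
| theta | 50.0 | 3.8 | 53.1 |
| theta | 90.0 | 13.1 | 34.9 |

(standard deviation of a reading: 1 percentage point)

- the winner by amount of E, in percent of the Z charged; "neither" if no more than 2 percentage points parts them (oak / cedar / neither)
- how much E is there at the end, in percent of the Z charged: oak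
- how much E is there at the end, in percent of the Z charged: cedar

The first entries came from alpha. Between 40.0 min and 60.0 min it had been fed on average 59.4% of its Z charge as Q. E held 14.4%, so, counting E as the one outlet, 45.0% stood free beside 38.5% of Z. That gave 0.644 /M/min, my trapping constant, the E made per minute divided by [Z][Q]. It is a reading from two points and carries their scatter. With that one outlet, Q falls pseudo-first-order at this constant times [Z], so I worked with the fraction of Q left, exp(−constant × ∫[Z]dt), and not with the E made.

Oak needed [Z]. In theta, Z and E together stood at 48.0% after 90.0 min, a loss that does not pass through E and that averages 0.00816 /min over that time when reckoned as first-order. The same reckoning at 50.0 min gave 0.0113 /min, more than at 90.0 min, so this loss is not first-order and I used the figure as an average only. Taking oak's Q at 0.7 of its charge on average, I put Z's average total loss in oak at 0.0180 /min. The exponent over 1.5 h came to 0.660, leaving 51.7% of oak's Q. The books closed with 45.9% of the Z charge as E and 49.1% as Q. For cedar I interpolated epsilon and alpha to 22.8%, less than my oak figure.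

The forecast named oak, with 35% for oak and 23% for cedar, since in oak “all Q is present from the start”. My oak stood 11 percentage points above its figure; for cedar it used the same interpolation.

Oak ended at 41.5% and cedar at 24.4%, under this scheme:

    Z ⇌ G (K = 0.470, k = 0.00250 /min)
    Q + E → D (k = 0.0230 /M/min)
    Z + Q → E (k = 0.650 /M/min)
    Q → J (k = 8.70 × 10⁻⁴ /min)
    2 Z → L (k = 0.270 /M/min)
    Q + D → X (k = 0.0780 /M/min)

At the start of oak, Z + Q to E used Z at 1.1 times the rate of the pairing of Z to L, and at 1.50 h at 2.6 times. L, each counting as two Z, ended at 27.9% in oak and 39.3% in cedar. With oak's final Z of 22%, my constant puts Q's half-life by that step at 3.52 h, where the flask has 3.5 h. The neighbour of oak with 0.0057 M of Z ended with 53% of its Z left; taking the logarithmic mean of that decline, the constant gives 20.6% of E, and that flask holds 19.5%.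

Readings and results are calculated for an exercise; noise was put on by code.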